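All runs are simulated for an exercise; scatter was added.

Between 5.00 min and 15.0 min of the elm run, substrate and target added together fell by 33 percentage points. We build the reckoning on that number, after setting out the problem.

| flask | substrate | reagent | initiator | remark | time |
|---|---|---|---|---|---|
| ash | 0.020 M | 0.026 M | 0.22 mM | run made earlier |  |
| elm | 0.020 M | 0.013 M | 0.22 mM | run made earlier |  |
| alder | 0.020 M | 0.019 M | 0.22 mM | run made earlier |  |
| Wednesday's | 0.020 M | 0.0260 M | 0.22 mM | one stirred flow tank at steady state, fed with the mixture as stated, mean residence time 15 min |  |
| Sunday's | 0.020 M | 0.0260 M (fed, over 15.0 min) | 0.22 mM | a stirred flask in which reagent is dosed at a steady rate over 15.0 min without added volume, worked up at 15 min | 15 min |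
| Tuesday's | 0.020 M (fed, over 15.0 min) | 0.0260 M | 0.22 mM | a stirred flask in which substrate is dosed at a steady rate over 15.0 min without added volume, worked up at 15 min | 15 min |
| Thursday's | 0.020 M | 0.0260 M | 0.22 mM | a closed flask charged with all of it at once and left for 15 min | 15 min |

- ash (time / min: target / %, substrate / %): 0.667: 15.0, 82.5; 1.33: 25.5, 64.4; 2.00: 32.7, 53.8; 3.00: 42.7, 37.0; 5.00: 51.4, 14.9; 10.0: 64.2, 1.2
- elm (time / min: target / %, substrate / %): 2.50: 17.9, 70.6; 5.00: 20.9, 52.9; 8.00: 20.4, 39.3; 10.0: 21.4, 34.4; 12.0: 19.6, 27.8; 15.0: 16.7, 23.6
- alder (time / min: target / %, substrate / %): 2.50: 25.6, 58.2; 5.00: 32.2, 35.2; 8.00: 37.5, 19.7; 10.0: 38.7, 11.7; 12.0: 38.8, 8.0; 15.0: 37.8, 4.2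

(readings scatter by 1 percentage point)

- the stated concentrations are those of everything mixed, before any reaction; amounts are the same in each set-up
- the analysis behind the earlier runs scatters by 1 percentage point, standard deviation
- the feed brings no volume worth counting
- the earlier runs were made in a closed, stirred flask

1. the set-up with the highest amount of target at the outlet or at the end, in percent of the substrate put in ("none" if the first two lie within 2 percentage points) (Wednesday's / Sunday's / Tuesday's / Thursday's / none)
2. amount of target at the outlet or at the end, in percent of the substrate put in, Wednesday's
3. amount of target at the outlet or at the end, in percent of the substrate put in, Sunday's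
4. amount of target at the outlet or at the end, in percent of the substrate put in, Tuesday's
5. amount of target at the outlet or at the end, in percent of the substrate put in, Thursday's

Making target turns one substrate into one target, so that step leaves the sum of the two columns unchanged. Something else lowers it. We read the tables column against column. In the elm run, c(substrate) stands at 34.4 % at 10.0 min and target sags from 21.4 % to 16.7 % by 15.0 min. In the alder run, with 11.7 % substrate at 10.0 min, target goes from 38.7 % to 37.8 %. In the ash run, between 5.00 min and 10.0 min, substrate falls to 1.2 % and the sum drops by 0.9 points, within the scatter.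

So we suppose that target is lost by meeting substrate, each turn taking one of each out of the sum. Dividing the elm drop by twice the elapsed time and the mean c(substrate) and mean target gives a reading for the loss constant of 0.194 M⁻¹ s⁻¹. With substrate held at its charge this is a pseudo-first-order loss, and it gives the target's life against substrate, the half-life of target at a stated c(substrate): 2.98 min at the full charge. It lengthens as substrate goes: at the ash run's last 1.2 % it is 248 min.

Our own reckoning therefore puts Thursday's, charged like the ash run, near that run's last 64.2 %. For Sunday's flask we commit to no figure; its dosing time of 15.0 min is longer than the life at the full charge.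

The forecast named Thursday's, with 46 % for Wednesday's, 33 % for Sunday's, 50 % for Tuesday's and 62 % for Thursday's, on the ground that “Excess reagent therefore protects the yield”.

The flasks give 56.8 % for Wednesday's, 16.3 % for Sunday's, 51.5 % for Tuesday's and 62.5 % for Thursday's, so the best is Thursday's.

    initiator → 2 initiating radical (k = 0.00534 s⁻¹)
    substrate + initiating radical → chain carrier (k = 3.15 × 10⁶ M⁻¹ s⁻¹)
    reagent + chain carrier → target + initiating radical (k = 80900 M⁻¹ s⁻¹)
    2 chain carrier → ended chains A (k = 6.20 × 10⁸ M⁻¹ s⁻¹)
    2 initiating radical → ended chains B (k = 1.00 × 10⁹ M⁻¹ s⁻¹)
    substrate + target → side product (k = 0.182 M⁻¹ s⁻¹)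

With substrate and reagent as charged, target in Thursday's flask has a half-life of 3.2 min by its turning into side product, shorter than the 15 min in the flask. Our late life of 248 min is longer than 150 min, and Thursday's target reads 62.5 % at that time. In Sunday's flask target falls from 16.3 % at 15 min to 1.55 % at 150 min, a mean halving time over that stretch of 39.8 min, longer than our life of 2.98 min at the full charge.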